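# Synthesis proposal for CNP0271206.1 (compound 12)

## Analysis of the target

1. Target 12 has one oxolane ring (O1, C2, C3, C4, C5). C2 carries a 3,4-dimethoxyphenyl group, C3 a CH2OH group, C4 a 3,4,5-trimethoxybenzoyl group, and C5 is a plain CH2.
2. The three stereocentres are contiguous. The SMILES reads as (2R,3R,4S), so aryl and CH2OH lie on the same face (2,3-cis) and the aroyl group lies on the other face (3,4-trans, 2,4-trans).
3. C4 is alpha to an aryl ketone and can epimerise, but trans to C3 is the more stable arrangement, so this centre corrects itself.
4. C2 is the hard centre. It is a benzylic ether carbon on a very electron-rich ring, C2–O1 ionises easily under acid, and the required 2,3-cis relation is the less stable one.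
5. Any ring closure through an equilibrating benzylic cation therefore ends at the wrong C2 epimer.
6. Other sensitive features are five aryl methyl ethers on two oxidisable rings and a gamma-hydroxy ketone. In the 3,4-trans series this ketone cannot close to a hemiketal.
7. The feature that invites the strategy is the chain C5–C4–C3–CH2OH. It has four carbons with oxygen at both ends (O1 and the hydroxyl O), which is the skeleton of but-2-ene-1,4-diol. In addition, O1–C2–C3–C(H2)OH is an aldol retron once that carbon is at aldehyde level.
8. Moving C2 from C3 onto the hydroxyl oxygen turns the oxolane into a seven-membered cyclic acetal of 1, a 1,3-dioxepine ring with a single stereocentre.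

## Retrosynthetic reasoning

**12 to 10 (through 11).**
- The ketone C=O is traced back to a C=CH2 group.
- A free aroyl group any earlier would make C4–H acidic. In the seven-membered precursor that C–H would be both alpha-keto and allylic, so it would racemise or slip into conjugation.
- The 1-arylethenyl group cannot enolise, already holds every carbon, and arrives in one piece.
- The forward reaction must cleave one hindered styrene-type alkene without touching two electron-rich rings.

**10 to 9.** The CH2OH group is raised to CHO. This costs one hydride reduction in the forward sense and exposes the aldol relation between C2 and the formyl carbon.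

**9 to 7 (through 8), the key disconnection.**
- The C2–C3 bond is cut and C2 is reconnected to the formyl oxygen, which gives the 4,5-dihydro-1,3-dioxepine 7.
- The cut is placed here because C2 is then at acetal level and needs no configuration of its own.
- Three stereocentres shrink to one, and the carbons fall apart into an aldehyde and a C4 diol.
- The forward reaction is a Lewis acid induced [1,3] O-to-C shift. It must form C2–C3, contract the ring from seven to five members, and set C2 and C3 from the one centre present, under kinetic control.

**7 to 3 and 6.**
- The bond between dioxepine C5 (later oxolane C4) and the alkenyl carbon is cut.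
- Compound 3 has a mirror plane and two enantiotopic alkene carbons. An asymmetric Heck reaction with 6 desymmetrises it, creates the only stereocentre that needs a chiral reagent, and moves the double bond into the enol ether position that the key step needs.

**3 to 1 and 2; 6 to 4 (through 5).** These are an acetalisation and an enol triflation of commodity chemicals.

## Alternatives that were turned down

**Alternative 1: the textbook route.**
- Disconnection: C4–C(=O) and C2–C3 on a butenolide core, then O1–C2.
- Forward key step: the lithiated dithiane A1 adds 1,4 to the parent five-membered butenolide. The lactone enolate is trapped with 1 to give hydroxy lactone A2. Lactone reduction, acid cycloetherification and dithiane hydrolysis follow.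
- Turned down for three reasons:
  - The tandem step gives the trans lactone, which maps onto a 3,4-cis oxolane and needs a late epimerisation.
  - The ether closure runs through the veratryl cation and therefore delivers the more stable 2,3-trans relation, which is wrong for 12.
  - Absolute control needs an auxiliary on the butenolide that must be attached and removed, so the step count is clearly higher.

**Alternative 2: the biomimetic route.**
- Disconnection: 12 is read as an oxidatively opened furofuran, so the bond between the hydroxyl oxygen and the ketone carbon is restored.
- Forward key step: a quinone oxidant abstracts a benzylic hydride from the endo-veratryl, exo-trimethoxyphenyl dioxabicyclooctane A3 in wet solvent. The hemiketal collapses to the all-cis hydroxy ketone A4, and base epimerises C4 to give 12.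
- Turned down for two reasons:
  - A3 has four stereocentres and two rings, so it is harder to make than 12.
  - Hydride abstraction prefers the position next to the better donor, the 3,4-dimethoxyphenyl ring. In the trimethoxy ring the para methoxy group is twisted out of conjugation and the two meta groups withdraw. The wrong ring would therefore open.

Key step: step 4

**Assumption.** (S)-tBu-PHOX is assumed to give the 5R configuration of 7 in step 3. If the sense of induction is opposite, the equally available (R)-ligand is used and nothing else changes.

**Locants.** Oxolane locants are O1, C2 (aryl), C3 (CH2OH or CHO), C4 (alkenyl or aroyl), C5. Dioxepine locants are O1, C2 (acetal), O3, C4, C5, C6, C7.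

## Route

Step 1
Reactants: 1 3,4-dimethoxybenzaldehyde; 2 (Z)-but-2-ene-1,4-diol
Product: 3 2-(3,4-dimethoxyphenyl)-4,7-dihydro-1,3-dioxepine
Conditions: p-TsOH·H2O (cat.), toluene, reflux, Dean–Stark trap
Reagents that add atoms: none
Why: Acid-catalysed acetalisation driven by azeotropic removal of water; the Z-diol is preorganised for the seven-membered ring. No stereocentre is formed, since C2 lies on the mirror plane of 3.

Step 2
Reactants: 4 1-(3,4,5-trimethoxyphenyl)ethanone
Product: 6 1-(3,4,5-trimethoxyphenyl)ethenyl trifluoromethanesulfonate, via potassium enolate 5 (not isolated)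
Conditions: KHMDS, THF, −78 °C; then PhNTf2, −78 to 0 °C
Reagents that add atoms: N-phenylbis(trifluoromethanesulfonimide), O=S(=O)(N(c1ccccc1)S(=O)(=O)C(F)(F)F)C(F)(F)F
Why: Irreversible deprotonation of a methyl ketone that has only one enolisable site, followed by O-sulfonylation of the enolate (enol triflate formation). The mild triflyl donor avoids ring sulfonylation of the electron-rich arene.

Step 3
Reactants: 3 2-(3,4-dimethoxyphenyl)-4,7-dihydro-1,3-dioxepine (excess); 6 1-(3,4,5-trimethoxyphenyl)ethenyl trifluoromethanesulfonate
Product: 7 (5R)-2-(3,4-dimethoxyphenyl)-5-[1-(3,4,5-trimethoxyphenyl)ethenyl]-4,5-dihydro-1,3-dioxepine (both C2 epimers)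
Conditions: Pd2(dba)3 (2.5 mol %), (S)-tBu-PHOX (6 mol %), i-Pr2NEt, 3 Å MS, benzene, 60 °C
Reagents that add atoms: none
Why: Intermolecular asymmetric Heck reaction on the cationic pathway, a known desymmetrisation of 4,7-dihydro-1,3-dioxepines; syn insertion puts the alkenyl group on C5 and Pd on C6, and since H5 is anti to Pd only a C7–H can eliminate, which gives the C6=C7 enol ether. The P,N ligand decides which enantiotopic alkene carbon is attacked on either face, so both C2 epimers should carry the same C5 configuration, and the fast release of Pd–H from this ligand class limits double-bond migration.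

Step 4
Reactants: 7 (5R)-2-(3,4-dimethoxyphenyl)-5-[1-(3,4,5-trimethoxyphenyl)ethenyl]-4,5-dihydro-1,3-dioxepine
Product: 9 (2R,3S,4R)-2-(3,4-dimethoxyphenyl)-4-[1-(3,4,5-trimethoxyphenyl)ethenyl]oxolane-3-carbaldehyde, via oxocarbenium silyl enol ether triflate 8 (not isolated)
Conditions: TMSOTf (20 mol %), 2,6-di-tert-butyl-4-methylpyridine (30 mol %), CH2Cl2, −78 °C, short contact time; Et3N quench at −78 °C; crude 9 used at once
Reagents that add atoms: none
Why: TMSOTf silylates the enol ether oxygen O1 and C2–O1 ionises to the ring-opened ion pair 8, an (E)-veratryl oxocarbenium ion tethered through O3–C4–C5 to a (Z)-silyl enol ether; C6 then attacks the cationic carbon in an intramolecular Mukaiyama aldol step and releases TMSOTf, so the net change is a [1,3] O-to-C shift that forms C2–C3 and contracts the seven-membered ring to the oxolane. The closest known reaction type is the Lewis acid mediated ring contraction of 2-aryl and 2,5-disubstituted 4,5-dihydro-1,3-dioxepines to oxolane-3-carbaldehydes. The single ring closes in a 5-(enolexo)-endo-trig mode, which is tight but usual for oxocarbenium electrophiles with their early transition state. C3 is controlled by the Heck-derived centre: allylic 1,3-strain with the Z-silyloxy group holds the C5–H bond in the plane of the enol ether, so tether and alkenyl group sit on opposite faces, the tether reaches only its own face, and the formyl group ends trans to the alkenyl group. C2 is set kinetically: in the compact synclinal arrangement the silyloxy-bearing carbon stays next to the oxocarbenium oxygen it has just left (least motion, Coulomb attraction) and the aryl group of the E-cation points to the face away from the C4 alkenyl group, which gives aryl cis to formyl and trans to alkenyl. Both C2 epimers of 7 give the same planar cation, so the mixture converges. The step needs the enol ether to outrun the styrene double bond (six-membered Prins closure), which its higher nucleophilicity and the hindered base that removes traces of TfOH should secure. It also needs the closure not to reverse, which the low temperature, short time and cold quench should secure.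

Step 5
Reactants: 9 (2R,3S,4R)-2-(3,4-dimethoxyphenyl)-4-[1-(3,4,5-trimethoxyphenyl)ethenyl]oxolane-3-carbaldehyde
Product: 10 [(2R,3R,4R)-2-(3,4-dimethoxyphenyl)-4-[1-(3,4,5-trimethoxyphenyl)ethenyl]oxolan-3-yl]methanol
Conditions: NaBH4, MeOH–CH2Cl2, −78 to −40 °C
Reagents that add atoms: none
Why: Borohydride reduction of an aldehyde, fast even at low temperature, which removes the acidity of C3–H and so locks the 2,3-cis relation. No stereocentre is made or touched; the descriptor at C3 changes only because the priorities change.

Step 6
Reactants: 10 [(2R,3R,4R)-2-(3,4-dimethoxyphenyl)-4-[1-(3,4,5-trimethoxyphenyl)ethenyl]oxolan-3-yl]methanol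
Product: 12 [(3S,4R,5R)-5-(3,4-dimethoxyphenyl)-4-(hydroxymethyl)oxolan-3-yl](3,4,5-trimethoxyphenyl)methanone, via vicinal diol 11 (not isolated)
Conditions: OsO4 (2 mol %), NaIO4, 2,6-lutidine, dioxane–H2O, rt
Reagents that add atoms: sodium periodate, [Na+].[O-]I(=O)(=O)=O (terminal source of the ketone oxygen); osmium tetroxide, O=[Os](=O)(=O)=O (transfers it)
Why: Lemieux–Johnson cleavage: catalytic dihydroxylation of the only alkene, then periodate cleavage of the 1,2-diol to the aryl ketone and formaldehyde; arenes, benzylic ether and primary alcohol are inert and lutidine buffers the medium. C4 becomes epimerisable only now and already holds the more stable trans arrangement, so it should stay (2R,3R,4S in the oxolane locants).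

## Compound list

1 | 3,4-dimethoxybenzaldehyde | COc1ccc(C=O)cc1OC | starting material
2 | (Z)-but-2-ene-1,4-diol | OC/C=C\CO | starting material
3 | 2-(3,4-dimethoxyphenyl)-4,7-dihydro-1,3-dioxepine | COc1ccc(C2OCC=CCO2)cc1OC | intermediate
4 | 1-(3,4,5-trimethoxyphenyl)ethanone | CC(=O)c1cc(OC)c(OC)c(OC)c1 | starting material
5 | potassium 1-(3,4,5-trimethoxyphenyl)ethenolate | [K+].[O-]C(=C)c1cc(OC)c(OC)c(OC)c1 | intermediate (not isolated)
6 | 1-(3,4,5-trimethoxyphenyl)ethenyl trifluoromethanesulfonate | C=C(OS(=O)(=O)C(F)(F)F)c1cc(OC)c(OC)c(OC)c1 | intermediate
7 | (5R)-2-(3,4-dimethoxyphenyl)-5-[1-(3,4,5-trimethoxyphenyl)ethenyl]-4,5-dihydro-1,3-dioxepine, C2 epimers | COc1ccc(C2OC[C@@H](C(=C)c3cc(OC)c(OC)c(OC)c3)C=CO2)cc1OC | intermediate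
8 | (E)-veratrylidene oxonium triflate of (2R,3Z)-2-[1-(3,4,5-trimethoxyphenyl)ethenyl]-4-(trimethylsilyloxy)but-3-en-1-ol | COc1ccc(/C=[O+]/C[C@@H](C(=C)c2cc(OC)c(OC)c(OC)c2)/C=C\O[Si](C)(C)C)cc1OC.[O-]S(=O)(=O)C(F)(F)F | intermediate (not isolated)
9 | (2R,3S,4R)-2-(3,4-dimethoxyphenyl)-4-[1-(3,4,5-trimethoxyphenyl)ethenyl]oxolane-3-carbaldehyde | COc1ccc([C@@H]2OC[C@@H](C(=C)c3cc(OC)c(OC)c(OC)c3)[C@@H]2C=O)cc1OC | intermediate
10 | [(2R,3R,4R)-2-(3,4-dimethoxyphenyl)-4-[1-(3,4,5-trimethoxyphenyl)ethenyl]oxolan-3-yl]methanol | COc1ccc([C@@H]2OC[C@@H](C(=C)c3cc(OC)c(OC)c(OC)c3)[C@@H]2CO)cc1OC | intermediate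
11 | 1-[(3S,4R,5R)-5-(3,4-dimethoxyphenyl)-4-(hydroxymethyl)oxolan-3-yl]-1-(3,4,5-trimethoxyphenyl)ethane-1,2-diol, carbinol epimers | COc1ccc([C@@H]2OC[C@@H](C(O)(CO)c3cc(OC)c(OC)c(OC)c3)[C@@H]2CO)cc1OC | intermediate (not isolated)
12 | [(3S,4R,5R)-5-(3,4-dimethoxyphenyl)-4-(hydroxymethyl)oxolan-3-yl](3,4,5-trimethoxyphenyl)methanone | COc1ccc([C@@H]2OC[C@@H](C(=O)c3cc(OC)c(OC)c(OC)c3)[C@@H]2CO)cc1OC | target

## Step count and risk

Total step count: 6. Longest linear sequence: 5 (steps 1, 3, 4, 5, 6; the branch through steps 2, 3, 4, 5, 6 is equally long).

**Step 4 (key step).**
- The most likely failure is loss of kinetic control. The veratryl group stabilises the oxocarbenium ion so well that the closure may become reversible, and the aryl group then drifts to the more stable 2,3-trans side.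
- Further risks are capture of the cation by the styrene double bond in a six-membered Prins closure, and collapse of the ion pair before the two C2 epimers of 7 have converged.

**Step 3.**
- The most likely failures are slow insertion of the hindered alpha-aryl alkenylpalladium species and re-addition of Pd–H, which moves the double bond out of the enol ether position or into conjugation and erases the stereocentre.
- Enantiodiscrimination may also be weakened, because the C2 aryl group makes the two alkene faces unequal.

**Step 5.**
- The most likely failure is epimerisation at C3, or beta-elimination of O1 (retro-oxa-Michael ring opening followed by reclosure). Either can occur while the beta-alkoxy aldehyde is handled or meets the basic borohydride medium, and either erodes the 2,3-cis relation.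
- Fallback, from 7 back to 10. The aldehyde is never set free.
  - The ring contraction is run with stoichiometric i-Bu3Al at low temperature.
  - The aluminium-bound aldehyde is reduced in place by beta-hydride transfer from an isobutyl group, as in aluminium-promoted rearrangement–reduction sequences of vinyl ethers.
  - Steps 4 and 5 thus merge into one operation and no new compound is made.

## Further compounds

F0 | step 5 | none | none
A1 | alternative 1 | 2-(3,4,5-trimethoxyphenyl)-1,3-dithiane | COc1cc(C2SCCCS2)cc(OC)c1OC
A2 | alternative 1 | trans-3-[(3,4-dimethoxyphenyl)(hydroxy)methyl]-4-[2-(3,4,5-trimethoxyphenyl)-1,3-dithian-2-yl]oxolan-2-one (one enantiomer and one carbinol epimer drawn) | COc1ccc([C@H](O)[C@H]2C(=O)OC[C@@H]2C3(SCCCS3)c4cc(OC)c(OC)c(OC)c4)cc1OC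
A3 | alternative 2 | endo-2-(3,4-dimethoxyphenyl)-exo-6-(3,4,5-trimethoxyphenyl)-3,7-dioxabicyclo[3.3.0]octane | COc1ccc([C@@H]2OC[C@H]3[C@@H]2CO[C@@H]3c4cc(OC)c(OC)c(OC)c4)cc1OC
A4 | alternative 2 | all-cis hydroxy ketone, the C4 epimer of 12 | COc1ccc([C@@H]2OC[C@H](C(=O)c3cc(OC)c(OC)c(OC)c3)[C@@H]2CO)cc1OC
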